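The synthesis is cut at N1'–C2' of ring B, the NH indole. C3' of ring B is bonded to N1 of ring A and to C3a', so it is traced back to the benzylic carbon of a 2,3-dibromo-6-nitrobenzyl group on N1 of 5-bromoindole; C2' comes from an aminomethylene carbon. Reducing the nitro group of the resulting β-dimethylamino-α-(indol-1-yl)-2-nitrostyrene 9 lets the new aniline nitrogen close the pyrrole ring of ring B with loss of dimethylamine. This should deliver the complete 1,3'-biindole 12 with the 5-, 4'- and 5'-bromines already in place. Three pyrrole-ring brominations (C3, C2', C2) finish the synthesis.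

Key step: step 6

Remark: unprimed locants refer to ring A (the N1-substituted indole) and primed locants to ring B (the NH indole). Enamine 9 is drawn as the Z isomer for definiteness; its geometry is not controlled and either isomer would serve.

Step 1
Reactants: 1 3-bromo-2-methylaniline
Product: 2 3,4-dibromo-2-methylaniline
Conditions: NBS (1.0 equiv), MeCN, 0 °C to rt
Reagents that add atoms: N-bromosuccinimide, O=C1CCC(=O)N1Br
Why: Electrophilic aromatic bromination directed by the amino group to its free para position C4 (the methyl group blocks one ortho site), so one equivalent of NBS in a polar solvent should give the 3,4-dibromo pattern, with the 6-bromo isomer expected only as a separable minor by-product.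

Step 2
Reactants: 2 3,4-dibromo-2-methylaniline
Product: 3 1,2-dibromo-3-methyl-4-nitrobenzene
Conditions: mCPBA (4 equiv), 1,2-dichloroethane, 80 °C
Reagents that add atoms: 3-chloroperbenzoic acid, OOC(=O)c1cccc(Cl)c1
Why: Peracid oxidation of a primary arylamine to the nitroarene; excess mCPBA at elevated temperature should carry nitrogen to the nitro level faster than azoxy coupling, and the aryl bromides and the methyl group are inert to the peracid.

Step 3
Reactants: 3 1,2-dibromo-3-methyl-4-nitrobenzene
Product: 4 1,2-dibromo-3-(bromomethyl)-4-nitrobenzene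
Conditions: NBS (1.1 equiv), AIBN (0.1 equiv), PhCF3, 90 °C
Reagents that add atoms: N-bromosuccinimide, O=C1CCC(=O)N1Br
Why: Wohl–Ziegler radical bromination at the only benzylic C–H position; the low stationary bromine concentration from NBS limits dibromination and the electron-poor ring is not brominated.

Step 4
Reactants: 4 1,2-dibromo-3-(bromomethyl)-4-nitrobenzene; 5 5-bromoindole
Product: 7 5-bromo-1-[(2,3-dibromo-6-nitrophenyl)methyl]indole, via sodium 5-bromoindol-1-ide 6 (not isolated)
Conditions: NaH (1.1 equiv), DMF, 0 °C; then 4, 0 °C to rt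
Reagents that add atoms: none
Why: SN2 N-alkylation of the preformed sodium indolide, which in DMF reacts with a primary benzylic bromide at nitrogen in preference to C3; no free base remains when 4 is added, which avoids base-induced self-condensation of the nitrobenzyl halide.

Step 5
Reactants: 7 5-bromo-1-[(2,3-dibromo-6-nitrophenyl)methyl]indole; 8 tert-butoxybis(dimethylamino)methane
Product: 9 (Z)-2-(5-bromoindol-1-yl)-2-(2,3-dibromo-6-nitrophenyl)-N,N-dimethylethenamine
Conditions: 8 (3 equiv), DMF, 110 °C, N2
Reagents that add atoms: tert-butoxybis(dimethylamino)methane (8), CN(C)C(OC(C)(C)C)N(C)C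
Why: Aminomethylenation of a CH-acid (the enamine-forming stage of the Leimgruber–Batcho synthesis): tert-butoxide released from the aminal ester deprotonates the benzylic CH2, which is acidified by the ortho-nitroaryl ring and the indolyl nitrogen, the carbanion adds to the bis(dimethylamino)methylium ion, and loss of dimethylamine gives the push–pull enamine.

Step 6
Reactants: 9 (Z)-2-(5-bromoindol-1-yl)-2-(2,3-dibromo-6-nitrophenyl)-N,N-dimethylethenamine
Product: 12 5-bromo-1-(4,5-dibromo-1H-indol-3-yl)indole, via amino enamine 10 (not isolated), via 2-(dimethylamino)indoline 11 (not isolated)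
Conditions: Fe powder (8 equiv), AcOH–EtOH (1:1), 80 °C
Reagents that add atoms: none
Why: Fe in AcOH reduces the nitro group by stepwise electron and proton transfer to aniline 10 without cleaving C–Br bonds; in the acidic medium the enamine is protonated at the carbon bearing N1 of ring A, the aniline nitrogen adds to the resulting iminium carbon to give aminal 11, and loss of dimethylamine aromatises the new ring. This is the reductive cyclization stage of the Leimgruber–Batcho indole synthesis, applied to an α-substituted β-dimethylamino-2-nitrostyrene. The one ring closed is the pyrrole ring of ring B, by 5-exo-trig attack of N1' on the iminium carbon that becomes C2'. No stereocentre remains, because elimination erases both sp3 centres of 11, and the enamine geometry is irrelevant because C-protonation frees rotation. The step needs chemoselective nitro reduction beside three aryl bromides and the C2=C3 bond of ring A, which a dissolving-metal reductant should secure where catalytic hydrogenation would not; the placement of bromine at C4' and C5' is fixed by the substitution pattern of the arene.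

Step 7
Reactants: 12 5-bromo-1-(4,5-dibromo-1H-indol-3-yl)indole
Product: 15 rivularin A [2,3,5-tribromo-1-(2,4,5-tribromo-1H-indol-3-yl)indole], via ring A 3-bromide 13 (not isolated), via 3,2'-dibromide 14 (not isolated)
Conditions: NBS (3.05 equiv, portionwise), THF, −78 °C to rt, dark
Reagents that add atoms: N-bromosuccinimide, O=C1CCC(=O)N1Br
Why: Electrophilic bromination of the three remaining pyrrole CH positions in the expected order of nucleophilicity (C3 of ring A, then C2' of the 3-substituted ring B, then C2 of the 3-bromoindole ring A) ahead of the bromine-deactivated benzo rings, following the known NBS conversions of N-substituted indoles into 2,3-dibromoindoles and of 3-substituted indoles into 2-bromoindoles.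

Compound list
1 | 3-bromo-2-methylaniline | Cc1c(N)cccc1Br | starting material
2 | 3,4-dibromo-2-methylaniline | Cc1c(N)ccc(Br)c1Br | intermediate
3 | 1,2-dibromo-3-methyl-4-nitrobenzene | Cc1c([N+](=O)[O-])ccc(Br)c1Br | intermediate
4 | 1,2-dibromo-3-(bromomethyl)-4-nitrobenzene | BrCc1c([N+](=O)[O-])ccc(Br)c1Br | intermediate
5 | 5-bromoindole | Brc1ccc2[nH]ccc2c1 | starting material
6 | sodium 5-bromoindol-1-ide (formed in the flask) | [Na+].Brc1ccc2[n-]ccc2c1 | intermediate
7 | 5-bromo-1-[(2,3-dibromo-6-nitrophenyl)methyl]indole | Brc1ccc2c(c1)ccn2Cc1c(Br)c(Br)ccc1[N+](=O)[O-] | intermediate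
8 | tert-butoxybis(dimethylamino)methane | CN(C)C(OC(C)(C)C)N(C)C | starting material
9 | (Z)-2-(5-bromoindol-1-yl)-2-(2,3-dibromo-6-nitrophenyl)-N,N-dimethylethenamine | CN(C)/C=C(\n1ccc2cc(Br)ccc12)c1c(Br)c(Br)ccc1[N+](=O)[O-] | intermediate
10 | (Z)-2-(6-amino-2,3-dibromophenyl)-2-(5-bromoindol-1-yl)-N,N-dimethylethenamine (amino enamine, formed in the flask) | CN(C)/C=C(\n1ccc2cc(Br)ccc12)c1c(Br)c(Br)ccc1N | intermediate
11 | 4,5-dibromo-3-(5-bromoindol-1-yl)-N,N-dimethyl-2,3-dihydro-1H-indol-2-amine (formed in the flask; mixture of diastereomers, configuration without consequence) | CN(C)C1Nc2ccc(Br)c(Br)c2C1n1ccc2cc(Br)ccc12 | intermediate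
12 | 5-bromo-1-(4,5-dibromo-1H-indol-3-yl)indole | Brc1ccc2c(c1)ccn2-c1c[nH]c2ccc(Br)c(Br)c12 | intermediate
13 | 3,5-dibromo-1-(4,5-dibromo-1H-indol-3-yl)indole (formed in the flask) | Brc1ccc2c(c1)c(Br)cn2-c1c[nH]c2ccc(Br)c(Br)c12 | intermediate
14 | 3,5-dibromo-1-(2,4,5-tribromo-1H-indol-3-yl)indole (formed in the flask) | Brc1ccc2c(c1)c(Br)cn2-c1c(Br)[nH]c2ccc(Br)c(Br)c12 | intermediate
15 | rivularin A, 2,3,5-tribromo-1-(2,4,5-tribromo-1H-indol-3-yl)indole | Brc1ccc2c(c1)c(Br)c(Br)n2-c1c(Br)[nH]c2ccc(Br)c(Br)c12 | target

Total step count: 7. Longest linear sequence: 7 steps (1 to 15); 5-bromoindole 5 and aminal ester 8 enter as purchased.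

Steps most likely to fail

Step 5. The benzylic CH2 lies between two ortho substituents and carries the indolyl group, so deprotonation and condensation may be slow, and base-induced decomposition of the ortho-nitrobenzyl system may compete at the temperature needed. The fallback sets out from 7 and replaces the thermal condensation by a stoichiometric carbanion formylation. Deprotonation with LiN(SiMe3)2 (2.2 equiv, THF, −78 °C) and Claisen-type C-formylation with ethyl formate should give 2-(5-bromoindol-1-yl)-2-(2,3-dibromo-6-nitrophenyl)acetaldehyde F1 (racemic, enolisable). Condensation of F1 with dimethylamine (THF, 4 Å molecular sieves, rt) would return to the route at 9.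

Step 6. The reduction may stall at the hydroxylamine stage and close to an N-hydroxyindole, the enamine carbon may be lost by hydrolysis and cleavage before ring closure, or bromine may be lost reductively. The fallback sets out from 7 and forms ring B through C2'–C3' instead of N1'–C2'. Nitro reduction with Fe and NH4Cl (EtOH–H2O, 80 °C) should give 3,4-dibromo-2-[(5-bromoindol-1-yl)methyl]aniline F2. N-formylation with acetic formic anhydride (THF, 0 °C) should give N-{3,4-dibromo-2-[(5-bromoindol-1-yl)methyl]phenyl}formamide F3. Dehydration with POCl3 and Et3N (CH2Cl2, 0 °C) should give 5-bromo-1-[(2,3-dibromo-6-isocyanophenyl)methyl]indole F4. Benzylic lithiation of F4 with LiN(iPr)2 (THF, −78 °C to rt) and attack of the carbanion on the isocyanide carbon (Ito–Saegusa indole synthesis) would come back to the route at 12.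

Step 7. Bromination of the benzo rings (C6 of ring A, C6' or C7' of ring B) may overtake the slow third substitution at the crowded C2 of ring A, and NBS may oxidise ring B. The fallback sets out from 7 and moves two of the three brominations ahead of ring closure. NBS (2.05 equiv, THF, −78 °C to rt) should give 2,3,5-tribromo-1-[(2,3-dibromo-6-nitrophenyl)methyl]indole F5. Condensation with 8 (DMF, 110 °C) should give (Z)-2-(2,3-dibromo-6-nitrophenyl)-N,N-dimethyl-2-(2,3,5-tribromoindol-1-yl)ethenamine F6. Buffered reductive cyclization with TiCl3 and NH4OAc (aqueous acetone, rt) should give 2,3,5-tribromo-1-(4,5-dibromo-1H-indol-3-yl)indole F7. A single NBS bromination (1.0 equiv, THF, −78 °C to 0 °C) at C2' of the 3-substituted ring B would then arrive at 15.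

Further compounds
F1 | step 5 | 2-(5-bromoindol-1-yl)-2-(2,3-dibromo-6-nitrophenyl)acetaldehyde (racemic) | O=CC(n1ccc2cc(Br)ccc12)c1c(Br)c(Br)ccc1[N+](=O)[O-]
F2 | step 6 | 3,4-dibromo-2-[(5-bromoindol-1-yl)methyl]aniline | Nc1ccc(Br)c(Br)c1Cn1ccc2cc(Br)ccc12
F3 | step 6 | N-{3,4-dibromo-2-[(5-bromoindol-1-yl)methyl]phenyl}formamide | O=CNc1ccc(Br)c(Br)c1Cn1ccc2cc(Br)ccc12
F4 | step 6 | 5-bromo-1-[(2,3-dibromo-6-isocyanophenyl)methyl]indole | [C-]#[N+]c1ccc(Br)c(Br)c1Cn1ccc2cc(Br)ccc12
F5 | step 7 | 2,3,5-tribromo-1-[(2,3-dibromo-6-nitrophenyl)methyl]indole | Brc1ccc2c(c1)c(Br)c(Br)n2Cc1c(Br)c(Br)ccc1[N+](=O)[O-]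
F6 | step 7 | (Z)-2-(2,3-dibromo-6-nitrophenyl)-N,N-dimethyl-2-(2,3,5-tribromoindol-1-yl)ethenamine | CN(C)/C=C(\n1c(Br)c(Br)c2cc(Br)ccc12)c1c(Br)c(Br)ccc1[N+](=O)[O-]
F7 | step 7 | 2,3,5-tribromo-1-(4,5-dibromo-1H-indol-3-yl)indole | Brc1ccc2c(c1)c(Br)c(Br)n2-c1c[nH]c2ccc(Br)c(Br)c12
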